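## Retrosynthetic overview

1. The methylene bridge is cut last: the C6–CH2 bond of the dienone ring comes from Michael addition of trione 21 to an o‑quinone methide released from the aminomethylated aromatic half 27 (made from phloroglucinol).
2. In the dearomatized ring (C1 carbonyl, C2 methyl, C3 OH, C4 quaternary, C5 OH, C6), the C2–C3 unit is lithium propynolate (MeC≡C–O⁻), made in the flask from 1,1‑dibromopropan‑2‑one, and C1/C6/C5/C4 are the four carbons of a 2‑silyl‑3‑ethoxycyclobutenone. One ring expansion makes C1–C2 and C3–C4.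
3. Enabling feature: the quaternary C4 lies para to the C1 carbonyl and between the oxygenated C3 and C5, so the polarity alternates around the ring (C1 electrophilic, C2 nucleophilic, C3 electrophilic, C4 nucleophilic). Because C4 carries two carbon substituents, a ynolate/vinylketene annulation that normally ends in a resorcinol must stop at the cyclohexadienone, which is the target ring.
4. Temporary elements: the four‑membered ring (its C1–C4 bond is cleaved), SiMe3 on C6, ethyl on O5, and the isobutyryl carbonyl held at the carbinol level. The carbinol carbon (from asymmetric hydrogenation) relays chirality to C4 and is then oxidized away.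
5. Ring order: aromatic ring bought; cyclobutenone by ketene/ynol ether [2+2]; six‑membered dienone ring in the key step; CH2 bridge last.

Key step: step 6

Assumption: in the 6π closure of step 6 the new bond is taken to form anti to isopropyl in the H‑eclipsed carbinol rotamer; if the other face is preferred, the (R)‑BINAP catalyst in step 1 gives the same final enantiomer by the same route.
Remark: enolized triones are drawn in one tautomer; 10 forms as both epimers at its ring sp3 carbon (left undefined in its SMILES), and these converge in step 6.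

## Route

Step 1
Reactants: 1 methyl 4-methyl-3-oxopentanoate
Product: 2 methyl (3R)-3-hydroxy-4-methylpentanoate
Conditions: H2 (50 atm), RuCl2[(S)-BINAP] (0.1 mol%), MeOH, 50 °C
Reagents that add atoms: none
Why: Noyori asymmetric hydrogenation of a β‑keto ester; the ester‑chelated ketone is reduced on the face fixed by (S)‑BINAP, which should give the (R)‑carbinol that later relays chirality.

Step 2
Reactants: 2 methyl (3R)-3-hydroxy-4-methylpentanoate; 3 1-bromo-3-methylbut-2-ene
Product: 4 methyl (2S,3S)-3-hydroxy-4-methyl-2-(3-methylbut-2-en-1-yl)pentanoate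
Conditions: LiN(i-Pr)2 (2.2 equiv), THF, −78 → −20 °C; 3, DMPU, −78 → 0 °C; 1 M HCl
Reagents that add atoms: none
Why: Fráter–Seebach alkylation of the chelated alkoxide–enolate dianion, anti to isopropyl; the C2 center is not needed later because it becomes a ketene carbon.

Step 3
Reactants: 4 methyl (2S,3S)-3-hydroxy-4-methyl-2-(3-methylbut-2-en-1-yl)pentanoate
Product: 5 (2S,3S)-3-hydroxy-4-methyl-2-(3-methylbut-2-en-1-yl)pentanoic acid
Conditions: LiOH·H2O, THF/MeOH/H2O, 40 °C; 1 M HCl
Reagents that add atoms: lithium hydroxide, [Li+].[OH-]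
Why: ester saponification; no other base‑labile group is present.

Step 4
Reactants: 5 (2S,3S)-3-hydroxy-4-methyl-2-(3-methylbut-2-en-1-yl)pentanoic acid
Product: 6 triethylsilyl (2S,3S)-4-methyl-2-(3-methylbut-2-en-1-yl)-3-(triethylsilyloxy)pentanoate
Conditions: Et3SiOTf (2.3 equiv), 2,6-lutidine, CH2Cl2, −78 → 0 °C; non-aqueous work-up
Reagents that add atoms: triethylsilyl triflate, CC[Si](CC)(CC)OS(=O)(=O)C(F)(F)F
Why: double O‑silylation; the silyl ester allows acid chloride formation under neutral conditions and the silyl ether masks the relay carbinol.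

Step 5
Reactants: 6 triethylsilyl (2S,3S)-4-methyl-2-(3-methylbut-2-en-1-yl)-3-(triethylsilyloxy)pentanoate; 7 (ethoxyethynyl)trimethylsilane
Product: 10 3-ethoxy-4-(3-methylbut-2-en-1-yl)-4-[(1S)-2-methyl-1-(triethylsilyloxy)propyl]-2-(trimethylsilyl)cyclobut-2-en-1-one, via acid chloride 8 (not isolated), via ketene 9 (not isolated)
Conditions: (COCl)2, DMF (cat.), CH2Cl2, 0 °C → rt; evaporate; 7 (1.5 equiv), Et3N, toluene, 70 °C
Reagents that add atoms: none
Why: silyl ester to acid chloride, dehydrochlorination to the dialkylketene and ketene–ynol ether [2+2] cycloaddition; the nucleophilic silyl‑bearing alkyne carbon bonds to the ketene carbonyl carbon, which fixes the regiochemistry.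

Step 6
Reactants: 10 3-ethoxy-4-(3-methylbut-2-en-1-yl)-4-[(1S)-2-methyl-1-(triethylsilyloxy)propyl]-2-(trimethylsilyl)cyclobut-2-en-1-one; 11 1,1-dibromopropan-2-one
Product: 18 (6R)-5-ethoxy-3-hydroxy-2-methyl-6-(3-methylbut-2-en-1-yl)-6-[(1S)-2-methyl-1-(triethylsilyloxy)propyl]cyclohexa-2,4-dien-1-one, via dibromoenolate 12 (not isolated), via bromolithio enolate 13 (not isolated), via lithium propynolate 14 (not isolated), via silylvinylketene 15 (not isolated), via oxidodienylketene 16 (not isolated), via silyl dienolate 17 (not isolated)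
Conditions: 10, toluene, 100 °C, then cooled; 11, LiN(SiMe3)2, THF, −78 °C, then t-BuLi (2.0 equiv), −78 → 0 °C; solutions combined at −78 °C → rt; 1 M HCl, THF, 0 °C
Reagents that add atoms: none
Why: Proposed new method: a Kowalski rearrangement supplies the ynolate free of alkoxide (deprotonation of 11 to the dibromoenolate 12, bromine–lithium exchange to 13, 1,2‑methyl shift with loss of LiBr to 14), thermal conrotatory 4π opening of 10 gives the silylvinylketene 15 (carbinol arm outward, prenyl inward), 14 adds through its methyl‑bearing carbon to the ketene carbonyl carbon from the side away from SiMe3 (first new ring bond, carbonyl carbon to C–Me), and the (Z)‑3‑oxidodienylketene 16 closes by a thermal disrotatory 6π electrocyclization between the new ketene carbon and the fully substituted enol ether terminus (second new ring bond, C–O carbon to the quaternary carbon), after which acid removes SiMe3 from carbon. The closest known reaction type is the anionic Danheiser‑type benzannulation of (trialkylsilyl)vinylketenes with lithium ynolates to resorcinols, together with the 6π closure of dienylketenes with disubstituted termini to cyclohexa‑2,4‑dienones; new here is that the fully substituted terminus stops the annulation at the dienone and that an allylic stereocenter is asked to control the closure. The six‑membered carbocycle is closed by the 6π electrocyclization, so the four‑membered ring is expanded by two carbons overall. The new quaternary stereocenter is controlled by the adjacent (S)‑silyloxy carbinol: in the rotamer with C–H eclipsing the enol ether double bond (A1,3 strain against OEt) the ketene carbon should bond anti to isopropyl, giving 6R, and the minor diastereomer should be separable by chromatography. The step needs C‑acylation with this connectivity and a Z enolate: the polarity match (ynolate carbon onto the ketene carbon, enol ether β‑carbon onto the new ketene) fixes the regiochemistry, while SiMe3 suppresses ketene [2+2] and dimerization and directs the ynolate to the vinyl side.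

Step 7
Reactants: 18 (6R)-5-ethoxy-3-hydroxy-2-methyl-6-(3-methylbut-2-en-1-yl)-6-[(1S)-2-methyl-1-(triethylsilyloxy)propyl]cyclohexa-2,4-dien-1-one
Product: 20 (6S)-5-ethoxy-3-hydroxy-2-methyl-6-(3-methylbut-2-en-1-yl)-6-(2-methylpropanoyl)cyclohexa-2,4-dien-1-one, via carbinol 19 (not isolated)
Conditions: HF·pyridine, pyridine, THF, 0 °C; then n-Pr4N[RuO4] (5 mol%), N-methylmorpholine N-oxide, 4 Å molecular sieves, CH2Cl2, 0 °C
Reagents that add atoms: none
Why: buffered fluoride desilylation followed at once by Ley–Griffith oxidation, a non‑electrophilic oxidant that should spare the enol carbon and the prenyl group; the relay stereocenter is erased and the carbinol is not stored because it can fragment by retro‑aldol with aromatization.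

Step 8
Reactants: 20 (6S)-5-ethoxy-3-hydroxy-2-methyl-6-(3-methylbut-2-en-1-yl)-6-(2-methylpropanoyl)cyclohexa-2,4-dien-1-one
Product: 21 (4R)-3,5-dihydroxy-2-methyl-4-(3-methylbut-2-en-1-yl)-4-(2-methylpropanoyl)cyclohexa-2,5-dien-1-one
Conditions: 1 M HCl, THF, 25 °C
Reagents that add atoms: water, O
Why: acid hydrolysis of the vinylogous ethyl ester by addition–elimination; dilute acid at room temperature should leave the prenyl group and the quaternary acyl center intact.

Step 9
Reactants: 22 benzene-1,3,5-triol; 23 2-methylpropanoyl chloride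
Product: 24 2-methyl-1-(2,4,6-trihydroxyphenyl)propan-1-one
Conditions: AlCl3 (3 equiv), CH2Cl2/MeNO2, 0 °C → rt; aq. HCl
Reagents that add atoms: none
Why: Friedel–Crafts acylation of phloroglucinol; the first acyl group deactivates the ring against a second acylation.

Step 10
Reactants: 24 2-methyl-1-(2,4,6-trihydroxyphenyl)propan-1-one; 3 1-bromo-3-methylbut-2-ene
Product: 25 2-methyl-1-[2,4,6-trihydroxy-3-(3-methylbut-2-en-1-yl)phenyl]propan-1-one
Conditions: 3 (1.0 equiv), 10% aq. KOH, 0 °C
Reagents that add atoms: none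
Why: C‑alkylation of the phloroglucinol phenoxide in water; the two free ring positions are equivalent, and limiting the bromide favors mono‑prenylation.

Step 11
Reactants: 25 2-methyl-1-[2,4,6-trihydroxy-3-(3-methylbut-2-en-1-yl)phenyl]propan-1-one; 26 N,N-dimethylmethylideneammonium iodide
Product: 27 1-[3-[(dimethylamino)methyl]-2,4,6-trihydroxy-5-(3-methylbut-2-en-1-yl)phenyl]-2-methylpropan-1-one
Conditions: CH2Cl2, rt; aq. NaHCO3
Reagents that add atoms: none
Why: Mannich reaction with a preformed iminium salt at the only free ring position, which installs the future bridge carbon as an o‑quinone methide precursor.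

Step 12
Reactants: 21 (4R)-3,5-dihydroxy-2-methyl-4-(3-methylbut-2-en-1-yl)-4-(2-methylpropanoyl)cyclohexa-2,5-dien-1-one; 27 1-[3-[(dimethylamino)methyl]-2,4,6-trihydroxy-5-(3-methylbut-2-en-1-yl)phenyl]-2-methylpropan-1-one
Product: 29 (4S)-3,5-dihydroxy-2-methyl-4-(3-methylbut-2-en-1-yl)-4-(2-methylpropanoyl)-6-[[2,4,6-trihydroxy-3-(3-methylbut-2-en-1-yl)-5-(2-methylpropanoyl)phenyl]methyl]cyclohexa-2,5-dien-1-one, via quinone methide 28 (not isolated)
Conditions: toluene, 80 °C, argon
Reagents that add atoms: none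
Why: the acidic trione protonates the benzylic amine, thermal loss of dimethylamine gives the o‑quinone methide, and Michael addition of the only C–H nucleophilic carbon of 21 (C6) should give the bridge; the quaternary stereocenter is not touched.

## Compound list

1 | methyl 4-methyl-3-oxopentanoate | COC(=O)CC(=O)C(C)C | starting material
2 | methyl (3R)-3-hydroxy-4-methylpentanoate | COC(=O)C[C@@H](O)C(C)C | intermediate
3 | 1-bromo-3-methylbut-2-ene (prenyl bromide) | CC(C)=CCBr | starting material
4 | methyl (2S,3S)-3-hydroxy-4-methyl-2-(3-methylbut-2-en-1-yl)pentanoate | COC(=O)[C@@H](CC=C(C)C)[C@@H](O)C(C)C | intermediate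
5 | (2S,3S)-3-hydroxy-4-methyl-2-(3-methylbut-2-en-1-yl)pentanoic acid | OC(=O)[C@@H](CC=C(C)C)[C@@H](O)C(C)C | intermediate
6 | triethylsilyl (2S,3S)-4-methyl-2-(3-methylbut-2-en-1-yl)-3-(triethylsilyloxy)pentanoate | CC[Si](CC)(CC)OC(=O)[C@@H](CC=C(C)C)[C@@H](O[Si](CC)(CC)CC)C(C)C | intermediate
7 | (ethoxyethynyl)trimethylsilane | CCOC#C[Si](C)(C)C | starting material
8 | (2S,3S)-4-methyl-2-(3-methylbut-2-en-1-yl)-3-(triethylsilyloxy)pentanoyl chloride | ClC(=O)[C@@H](CC=C(C)C)[C@@H](O[Si](CC)(CC)CC)C(C)C | intermediate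
9 | (3S)-4-methyl-2-(3-methylbut-2-en-1-yl)-3-(triethylsilyloxy)pent-1-en-1-one (ketene) | O=C=C(CC=C(C)C)[C@@H](O[Si](CC)(CC)CC)C(C)C | intermediate
10 | 3-ethoxy-4-(3-methylbut-2-en-1-yl)-4-[(1S)-2-methyl-1-(triethylsilyloxy)propyl]-2-(trimethylsilyl)cyclobut-2-en-1-one (both ring-carbon epimers) | CCOC1=C([Si](C)(C)C)C(=O)C1(CC=C(C)C)[C@@H](O[Si](CC)(CC)CC)C(C)C | intermediate
11 | 1,1-dibromopropan-2-one | CC(=O)C(Br)Br | starting material
12 | lithium 1,1-dibromoprop-1-en-2-olate | CC([O-])=C(Br)Br.[Li+] | intermediate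
13 | lithium 1-bromo-1-lithioprop-1-en-2-olate (either double-bond geometry) | CC([O-])=C([Li])Br.[Li+] | intermediate
14 | lithium prop-1-yn-1-olate | CC#C[O-].[Li+] | intermediate
15 | (3Z,5S)-3-ethoxy-6-methyl-4-(3-methylbut-2-en-1-yl)-5-(triethylsilyloxy)-2-(trimethylsilyl)hepta-1,3-dien-1-one (silylvinylketene) | O=C=C([Si](C)(C)C)/C(OCC)=C(\CC=C(C)C)[C@@H](O[Si](CC)(CC)CC)C(C)C | intermediate
16 | lithium 3-oxidodienylketene from C-acylation of 14 by 15 (ketenyl group cis to the ethoxy-bearing carbon) | O=C=C(C)/C([O-])=C([Si](C)(C)C)\C(OCC)=C(/CC=C(C)C)[C@@H](O[Si](CC)(CC)CC)C(C)C.[Li+] | intermediate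
17 | lithium enolate of the C-silylated ring-closure product (4-trimethylsilyl derivative of 18, as its 3-olate) | CCOC1=C([Si](C)(C)C)C([O-])=C(C)C(=O)[C@]1(CC=C(C)C)[C@@H](O[Si](CC)(CC)CC)C(C)C.[Li+] | intermediate
18 | (6R)-5-ethoxy-3-hydroxy-2-methyl-6-(3-methylbut-2-en-1-yl)-6-[(1S)-2-methyl-1-(triethylsilyloxy)propyl]cyclohexa-2,4-dien-1-one | CCOC1=CC(O)=C(C)C(=O)[C@]1(CC=C(C)C)[C@@H](O[Si](CC)(CC)CC)C(C)C | intermediate
19 | (6R)-5-ethoxy-3-hydroxy-6-[(1S)-1-hydroxy-2-methylpropyl]-2-methyl-6-(3-methylbut-2-en-1-yl)cyclohexa-2,4-dien-1-one | CCOC1=CC(O)=C(C)C(=O)[C@]1(CC=C(C)C)[C@@H](O)C(C)C | intermediate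
20 | (6S)-5-ethoxy-3-hydroxy-2-methyl-6-(3-methylbut-2-en-1-yl)-6-(2-methylpropanoyl)cyclohexa-2,4-dien-1-one | CCOC1=CC(O)=C(C)C(=O)[C@]1(CC=C(C)C)C(=O)C(C)C | intermediate
21 | (4R)-3,5-dihydroxy-2-methyl-4-(3-methylbut-2-en-1-yl)-4-(2-methylpropanoyl)cyclohexa-2,5-dien-1-one | C1=C(O)[C@@](CC=C(C)C)(C(=O)C(C)C)C(O)=C(C)C1=O | intermediate
22 | benzene-1,3,5-triol (phloroglucinol) | Oc1cc(O)cc(O)c1 | starting material
23 | 2-methylpropanoyl chloride | CC(C)C(Cl)=O | starting material
24 | 2-methyl-1-(2,4,6-trihydroxyphenyl)propan-1-one | CC(C)C(=O)c1c(O)cc(O)cc1O | intermediate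
25 | 2-methyl-1-[2,4,6-trihydroxy-3-(3-methylbut-2-en-1-yl)phenyl]propan-1-one | CC(C)=CCc1c(O)cc(O)c(C(=O)C(C)C)c1O | intermediate
26 | N,N-dimethylmethylideneammonium iodide | C=[N+](C)C.[I-] | starting material
27 | 1-[3-[(dimethylamino)methyl]-2,4,6-trihydroxy-5-(3-methylbut-2-en-1-yl)phenyl]-2-methylpropan-1-one | CC(C)=CCc1c(O)c(CN(C)C)c(O)c(C(=O)C(C)C)c1O | intermediate
28 | 3,5-dihydroxy-6-methylidene-2-(3-methylbut-2-en-1-yl)-4-(2-methylpropanoyl)cyclohexa-2,4-dien-1-one (o-quinone methide) | C=C1C(=O)C(CC=C(C)C)=C(O)C(C(=O)C(C)C)=C1O | intermediate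
29 | (4S)-3,5-dihydroxy-2-methyl-4-(3-methylbut-2-en-1-yl)-4-(2-methylpropanoyl)-6-[[2,4,6-trihydroxy-3-(3-methylbut-2-en-1-yl)-5-(2-methylpropanoyl)phenyl]methyl]cyclohexa-2,5-dien-1-one | CC(C)=CCc1c(O)c(CC2=C(O)[C@@](CC=C(C)C)(C(=O)C(C)C)C(O)=C(C)C2=O)c(O)c(C(=O)C(C)C)c1O | target

## Step count and risks

Total steps: 12. Longest linear sequence: 9 steps (1, 2, 3, 4, 5, 6, 7, 8, 12).

**Step 6 (carries the new-method label).** The ynolate may add from the silyl side and give an enolate geometry that cannot cyclize. The carbenoid rearrangement may be incomplete, so that residual organolithium consumes the ketene. The vinylketene may be lost by 1,5‑hydrogen shift or oligomerization before it is trapped. Facial selectivity in the 6π closure may be poor. The fallback uses known neutral pericyclic chemistry; it sets out from 6 and comes back at 21. Compound 6 is taken through acid chloride 8 and ketene 9 as in step 5, but the ketene is trapped with ethoxyacetylene in place of 7, which should give the silicon‑free cyclobutenone F1. Heating F1 with commercial 1‑ethoxyprop‑1‑yne in toluene (80–110 °C) is a Danheiser benzannulation run on a fully substituted terminus. It proceeds by 4π opening to the vinylketene F2, ketene–alkyne [2+2] cycloaddition to the 4‑vinylcyclobutenone F3, a second 4π opening to the dienylketene F4, and 6π closure to the 3,5‑diethoxy dienone F5. F5 has the ring constitution of 18, reached through a different set of ring bonds. Under the conditions of step 7, HF·pyridine should give the carbinol F6 and the oxidation the ketone F7. Under the conditions of step 8 both enol ethers of F7 are hydrolyzed, and the route is rejoined at 21.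

**Step 5.** Dehydrochlorination of the hindered acid chloride may be slow, triethylsilanol may be lost by β‑elimination, and the cycloaddition to the silylated ynol ether may be sluggish. The fallback replaces the ketene by a more electrophilic keteniminium ion; it sets out from 6 and comes back at 10. Acid chloride 8, made from 6 as before, is treated with dimethylamine to give the amide F8. Triflic anhydride and 2,4,6‑collidine in CH2Cl2 convert F8 into the keteniminium triflate F9. Keteniminium–alkyne [2+2] cycloaddition of F9 with 7 gives the cyclobuteniminium triflate F10, and aqueous NaHCO3 hydrolysis of F10 gives 10.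

**Step 7.** Once the carbinol is unmasked it may fragment by a retro‑aldol path (loss of isobutyraldehyde with aromatization), and the free enol carbon may be oxidized. The fallback caps the vinylogous acid before the carbinol is exposed; it sets out from 18 and comes back at 21. O‑Methylation of 18 with Me3SiCHN2 in toluene/MeOH gives the methyl ether F11 (drawn as the 3‑methoxy isomer; the other O‑methyl isomer converges later). HF·pyridine then gives the carbinol F12, which no longer has an acidic enol proton to assist fragmentation. Dess–Martin periodinane with NaHCO3 gives the ketone F13, and under the conditions of step 8 both enol ethers of F13 are hydrolyzed to 21.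

## Further compounds

F1 | step 6 | 3-ethoxy-4-(3-methylbut-2-en-1-yl)-4-[(1S)-2-methyl-1-(triethylsilyloxy)propyl]cyclobut-2-en-1-one (both ring-carbon epimers) | CCOC1=CC(=O)C1(CC=C(C)C)[C@@H](O[Si](CC)(CC)CC)C(C)C
F2 | step 6 | (3Z,5S)-3-ethoxy-6-methyl-4-(3-methylbut-2-en-1-yl)-5-(triethylsilyloxy)hepta-1,3-dien-1-one (vinylketene) | O=C=C/C(OCC)=C(\CC=C(C)C)[C@@H](O[Si](CC)(CC)CC)C(C)C
F3 | step 6 | 3-ethoxy-2-methyl-4-[(1Z,3S)-1-ethoxy-4-methyl-2-(3-methylbut-2-en-1-yl)-3-(triethylsilyloxy)pent-1-en-1-yl]cyclobut-2-en-1-one (both ring-carbon epimers) | O=C1C(C)=C(OCC)C1/C(OCC)=C(\CC=C(C)C)[C@@H](O[Si](CC)(CC)CC)C(C)C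
F4 | step 6 | dienylketene from ring opening of F3 (ketenyl group cis to the ethoxy-bearing carbon) | O=C=C(C)/C(OCC)=C\C(OCC)=C(/CC=C(C)C)[C@@H](O[Si](CC)(CC)CC)C(C)C
F5 | step 6 | (6R)-3,5-diethoxy-2-methyl-6-(3-methylbut-2-en-1-yl)-6-[(1S)-2-methyl-1-(triethylsilyloxy)propyl]cyclohexa-2,4-dien-1-one | CCOC1=CC(OCC)=C(C)C(=O)[C@]1(CC=C(C)C)[C@@H](O[Si](CC)(CC)CC)C(C)C
F6 | step 6 | (6R)-3,5-diethoxy-6-[(1S)-1-hydroxy-2-methylpropyl]-2-methyl-6-(3-methylbut-2-en-1-yl)cyclohexa-2,4-dien-1-one | CCOC1=CC(OCC)=C(C)C(=O)[C@]1(CC=C(C)C)[C@@H](O)C(C)C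
F7 | step 6 | (6S)-3,5-diethoxy-2-methyl-6-(3-methylbut-2-en-1-yl)-6-(2-methylpropanoyl)cyclohexa-2,4-dien-1-one | CCOC1=CC(OCC)=C(C)C(=O)[C@]1(CC=C(C)C)C(=O)C(C)C
F8 | step 5 | (2S,3S)-N,N,4-trimethyl-2-(3-methylbut-2-en-1-yl)-3-(triethylsilyloxy)pentanamide | CN(C)C(=O)[C@@H](CC=C(C)C)[C@@H](O[Si](CC)(CC)CC)C(C)C
F9 | step 5 | keteniminium triflate derived from F8 | C[N+](C)=C=C(CC=C(C)C)[C@@H](O[Si](CC)(CC)CC)C(C)C.[O-]S(=O)(=O)C(F)(F)F
F10 | step 5 | N,N-dimethyl cyclobuteniminium triflate corresponding to 10 | CCOC1=C([Si](C)(C)C)C(=[N+](C)C)C1(CC=C(C)C)[C@@H](O[Si](CC)(CC)CC)C(C)C.[O-]S(=O)(=O)C(F)(F)F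
F11 | step 7 | (6R)-5-ethoxy-3-methoxy-2-methyl-6-(3-methylbut-2-en-1-yl)-6-[(1S)-2-methyl-1-(triethylsilyloxy)propyl]cyclohexa-2,4-dien-1-one | CCOC1=CC(OC)=C(C)C(=O)[C@]1(CC=C(C)C)[C@@H](O[Si](CC)(CC)CC)C(C)C
F12 | step 7 | (6R)-5-ethoxy-6-[(1S)-1-hydroxy-2-methylpropyl]-3-methoxy-2-methyl-6-(3-methylbut-2-en-1-yl)cyclohexa-2,4-dien-1-one | CCOC1=CC(OC)=C(C)C(=O)[C@]1(CC=C(C)C)[C@@H](O)C(C)C
F13 | step 7 | (6S)-5-ethoxy-3-methoxy-2-methyl-6-(3-methylbut-2-en-1-yl)-6-(2-methylpropanoyl)cyclohexa-2,4-dien-1-one | CCOC1=CC(OC)=C(C)C(=O)[C@]1(CC=C(C)C)C(=O)C(C)C
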